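The pyranone ring of the chromone is dismantled at O1–C8a, C4–C4a and O1–C2. This works because, on the benzo ring, O1 (at C8a) and the C4 carbonyl (at C4a) sit ortho to each other and C4a is flanked by the oxygenated C5. That is the pattern left when an O-nucleophile captures a 3-alkoxyaryne at its remote carbon. In one operation 3,5-dimethoxybenzyne inserts into the acyl C–O bond of a 2-alkynoic acid, and the unmasked phenoxide closes the ring by conjugate addition. The partners are 3,5-dimethoxy-2-(trimethylsilyl)phenyl triflate and hexatriacont-2-ynoic acid. Chelation-guided 5-O-demethylation finishes the synthesis.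

Key step: step 7

Remark 1: the target SMILES holds no stereocentre and no stereogenic double bond. The compound is achiral, so no stereocontrol is needed and the question of a single enantiomer does not arise.
Remark 2 (carbon count): C22 + C11 give the C33 side chain, the two acetylide carbons become C2 and C3, and the CO2 carbon becomes C4.

Step 1
Reactants: 1 3,5-dimethoxyphenol
Product: 2 3,5-dimethoxyphenyl N-isopropylcarbamate
Conditions: iPrNCO (1.5 equiv), Et3N (0.2 equiv), CH2Cl2, rt
Reagents that add atoms: isopropyl isocyanate, CC(C)N=C=O
Why: Amine-catalysed addition of the phenol O–H to the isocyanate (carbamoylation) should cleanly install an N–H carbamate that is a strong directing group and can later be removed with mild base.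

Step 2
Reactants: 2 3,5-dimethoxyphenyl N-isopropylcarbamate
Product: 6 3,5-dimethoxy-2-(trimethylsilyl)phenyl N-isopropylcarbamate, via N-silyl carbamate 3 (not isolated), via aryllithium 4 (not isolated), via bis-silyl carbamate 5 (not isolated)
Conditions: TBSOTf, TMEDA, Et2O, 0 °C → rt; n-BuLi, TMEDA, −78 °C; TMSCl, −78 °C → rt; cold sat. aq. NaHSO4 work-up
Reagents that add atoms: chlorotrimethylsilane, C[Si](C)(C)Cl; tert-butyldimethylsilyl trifluoromethanesulfonate, CC(C)(C)[Si](C)(C)OS(=O)(=O)C(F)(F)F (its silyl group stays only in 3–5); n-butyllithium, [Li]CCCC (its lithium stays only in 4)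
Why: In this directed ortho-metalation, transient N-silylation masks the acidic N–H, the O-carbamate steers n-BuLi/TMEDA to C2 (shared with the 3-methoxy group and so preferred over C4 between the two weaker methoxy directors), TMSCl traps the aryllithium, and the labile N–Si bond is hydrolysed on work-up.

Step 3
Reactants: 6 3,5-dimethoxy-2-(trimethylsilyl)phenyl N-isopropylcarbamate
Product: 8 3,5-dimethoxy-2-(trimethylsilyl)phenyl trifluoromethanesulfonate, via silylphenol 7 (not isolated)
Conditions: DBU, Et2NH, MeCN, 40 °C; then PhNTf2, rt
Reagents that add atoms: N-phenylbis(trifluoromethanesulfonimide), O=S(=O)(N(c1ccccc1)S(=O)(=O)C(F)(F)F)C(F)(F)F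
Why: DBU triggers E1cB loss of isopropyl isocyanate from the N–H carbamate (scavenged by Et2NH) and the phenoxide is O-triflylated in the same pot by the mild donor PhNTf2, so the electron-rich, protodesilylation-prone arylsilane never meets acid.

Step 4
Reactants: 9 1-bromodocosane, 10 1,11-dibromoundecane
Product: 12 1-bromotritriacontane, via docosylmagnesium bromide 11 (not isolated)
Conditions: 9, Mg, THF, 45 °C; then slow addition to 10 (4 equiv), Li2CuCl4 (3 mol %), NMP, THF, 20 °C; surplus 10 removed by trituration with cold acetone
Reagents that add atoms: magnesium, [Mg] (stays only in 11)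
Why: Copper-catalysed alkyl–alkyl Grignard cross-coupling (Kochi-type, NMP-accelerated) displaces a primary bromide cleanly, and slow addition of 11 to a large excess of the symmetrical dibromide should hold the reaction at mono-substitution, the much more soluble 10 being easy to separate from the waxy product.

Step 5
Reactants: 12 1-bromotritriacontane, 13 lithium acetylide ethylenediamine complex
Product: 14 pentatriacont-1-yne
Conditions: 13 (3 equiv), DMSO–THF, rt → 40 °C
Reagents that add atoms: none
Why: This is an SN2 alkylation of lithium acetylide by an unhindered primary bromide in a dipolar aprotic medium, with THF as co-solvent and gentle warming to keep the long chain in solution.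

Step 6
Reactants: 14 pentatriacont-1-yne
Product: 16 hexatriacont-2-ynoic acid, via lithium alkynide 15 (not isolated)
Conditions: n-BuLi, THF, 0 °C → rt; dry CO2 (g), 0 °C → rt; 1 M HCl
Reagents that add atoms: carbon dioxide, O=C=O; n-butyllithium, [Li]CCCC (its lithium stays only in 15)
Why: Deprotonation of the terminal alkyne and carboxylation of the alkynyllithium is the standard entry to 2-alkynoic acids, and the polar acid can here be freed from the inert hydrocarbons carried along from step 4.

Step 7
Reactants: 8 3,5-dimethoxy-2-(trimethylsilyl)phenyl trifluoromethanesulfonate, 16 hexatriacont-2-ynoic acid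
Product: 19 5,7-dimethoxy-2-tritriacontylchromone, via 3,5-dimethoxybenzyne 17 (not isolated), via hydroxyaryl ynone 18 (not isolated)
Conditions: 16 pre-stirred with CsF (4 equiv), then 8 (1.5 equiv), dilute THF, 125 °C, sealed tube
Reagents that add atoms: none
Why: Fluoride strips silicon from 8 and triflate departs to give aryne 17, whose triple bond is distorted by the flanking methoxy group so that the carbon destined to be C8a is the flatter, more electrophilic terminus. The carboxylate oxygen of 16 therefore bonds to C8a and the charge develops at C4a beside the inductively withdrawing C5–O bond, which is the regioselectivity the step depends on and which the substrate's own C5 methoxy group secures. The aryl anion adds to its own ester carbonyl (4-exo-trig, transient four-membered alkoxide), and ring opening with C–O cleavage shifts the acyl group from oxygen to carbon, forming C4a–C4 and exposing the phenoxide of ynone 18. That phenoxide adds to the β-alkyne carbon in a 6-endo-dig oxa-Michael closure (O1–C2) that builds the pyranone ring, and the proton that began on the acid ends at C3. The closest known reaction type is the fluoride-induced aryne σ-insertion into the C–O bond of carboxylic acids, which gives o-hydroxyaryl ketones and runs on to chromones and flavones with 2-alkynoic acids, hot dilute THF and excess CsF favouring acyl transfer over proton quench of the aryl anion. No stereocentre is formed.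

Step 8
Reactants: 19 5,7-dimethoxy-2-tritriacontylchromone
Product: 21 5-hydroxy-7-methoxy-2-tritriacontylchromone (target), via dichloroboron chelate 20 (not isolated)
Conditions: BCl3 (1 M in CH2Cl2, 2 equiv), CH2Cl2, 0 °C → rt; aq. HCl work-up
Reagents that add atoms: boron trichloride, ClB(Cl)Cl (its atoms stay only in 20)
Why: In this chelation-directed Lewis-acid ether cleavage BCl3 binds the C4 carbonyl and the peri C5 oxygen in a six-membered chelate and chloride removes only that methyl group, while the unchelated 7-methoxy group, the pyranone and the alkyl chain should be untouched.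

Compound list
1 | 3,5-dimethoxyphenol | COc1cc(O)cc(OC)c1 | starting material
2 | 3,5-dimethoxyphenyl N-isopropylcarbamate | COc1cc(OC)cc(OC(=O)NC(C)C)c1 | intermediate
3 | 3,5-dimethoxyphenyl N-(tert-butyldimethylsilyl)-N-isopropylcarbamate (in situ) | COc1cc(OC)cc(OC(=O)N(C(C)C)[Si](C)(C)C(C)(C)C)c1 | intermediate
4 | 2-lithio-3,5-dimethoxyphenyl N-(tert-butyldimethylsilyl)-N-isopropylcarbamate (in situ) | COc1cc(OC)c([Li])c(OC(=O)N(C(C)C)[Si](C)(C)C(C)(C)C)c1 | intermediate
5 | 3,5-dimethoxy-2-(trimethylsilyl)phenyl N-(tert-butyldimethylsilyl)-N-isopropylcarbamate (in situ) | COc1cc(OC)c([Si](C)(C)C)c(OC(=O)N(C(C)C)[Si](C)(C)C(C)(C)C)c1 | intermediate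
6 | 3,5-dimethoxy-2-(trimethylsilyl)phenyl N-isopropylcarbamate | COc1cc(OC)c([Si](C)(C)C)c(OC(=O)NC(C)C)c1 | intermediate
7 | 3,5-dimethoxy-2-(trimethylsilyl)phenol (in situ) | COc1cc(O)c([Si](C)(C)C)c(OC)c1 | intermediate
8 | 3,5-dimethoxy-2-(trimethylsilyl)phenyl trifluoromethanesulfonate | COc1cc(OC)c([Si](C)(C)C)c(OS(=O)(=O)C(F)(F)F)c1 | intermediate
9 | 1-bromodocosane | CCCCCCCCCCCCCCCCCCCCCCBr | starting material
10 | 1,11-dibromoundecane | BrCCCCCCCCCCCBr | starting material
11 | docosylmagnesium bromide (in situ) | CCCCCCCCCCCCCCCCCCCCCC[Mg]Br | intermediate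
12 | 1-bromotritriacontane | CCCCCCCCCCCCCCCCCCCCCCCCCCCCCCCCCBr | intermediate
13 | lithium acetylide ethylenediamine complex | [Li]C#C.NCCN | starting material
14 | pentatriacont-1-yne | CCCCCCCCCCCCCCCCCCCCCCCCCCCCCCCCCC#C | intermediate
15 | lithium pentatriacont-1-yn-1-ide (in situ) | CCCCCCCCCCCCCCCCCCCCCCCCCCCCCCCCCC#C[Li] | intermediate
16 | hexatriacont-2-ynoic acid | CCCCCCCCCCCCCCCCCCCCCCCCCCCCCCCCCC#CC(=O)O | intermediate
17 | 3,5-dimethoxybenzyne (in situ) | COC1=CC(OC)=CC#C1 | intermediate
18 | 1-(2-hydroxy-4,6-dimethoxyphenyl)hexatriacont-2-yn-1-one (in situ, as its phenoxide) | CCCCCCCCCCCCCCCCCCCCCCCCCCCCCCCCCC#CC(=O)c1c(O)cc(OC)cc1OC | intermediate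
19 | 5,7-dimethoxy-2-tritriacontylchromone | CCCCCCCCCCCCCCCCCCCCCCCCCCCCCCCCCc1cc(=O)c2c(OC)cc(OC)cc2o1 | intermediate
20 | 5-(dichloroboryloxy)-7-methoxy-2-tritriacontylchromone (in situ, boron chelated by the C4 carbonyl) | CCCCCCCCCCCCCCCCCCCCCCCCCCCCCCCCCc1cc(=O)c2c(OB(Cl)Cl)cc(OC)cc2o1 | intermediate
21 | 5-hydroxy-7-methoxy-2-tritriacontylchromone | CCCCCCCCCCCCCCCCCCCCCCCCCCCCCCCCCc1cc(=O)c2c(O)cc(OC)cc2o1 | target

Total step count: 8 (three to the aryne precursor, three to the acid, the key step, and the demethylation).
Longest linear sequence: 5 steps (9 → 12 → 14 → 16 → 19 → 21; the branch 1 → 2 → 6 → 8 → 19 → 21 is equally long).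

Steps most likely to fail

1. Step 7.
- **What may go wrong:** proton transfer to the aryl anion may outrun acyl migration, so the sequence stops at plain O-arylation. The alkynoate may also decarboxylate thermally, or the silyl triflate may lose silicon by protodesilylation before the aryne is released.
- **Fallback:** C-acylation of an o-hydroxyacetophenone (Baker–Venkataraman type) followed by cyclodehydration, with no aryne. It sets out from 12 and comes back at 19.
- **Route:** Bromide 12 is treated with Mg in warm THF to give tritriacontylmagnesium bromide F1, which is carboxylated with CO2 to tetratriacontanoic acid F2. SOCl2 converts this into tetratriacontanoyl chloride F3. F3 and commercial 2'-hydroxy-4',6'-dimethoxyacetophenone are combined with LiHMDS (3 equiv, THF, −78 °C → rt) to give 1-(2-hydroxy-4,6-dimethoxyphenyl)hexatriacontane-1,3-dione F4. Catalytic H2SO4 in hot AcOH then closes the pyranone by loss of water to give 19.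

2. Step 5.
- **What may go wrong:** substitution may be very slow because the waxy bromide hardly dissolves in the DMSO-rich medium, and E2 elimination and base-induced alkyne migration may take over on heating.
- **Fallback:** the order of bond formation is changed so that the acetylide SN2 runs on a short, soluble electrophile. It sets out from 10 and 11 and comes back at 14.
- **Route:** Commercial lithium (trimethylsilyl)acetylide is alkylated with an excess of 10 (THF/DMPU) to give (13-bromotridec-1-yn-1-yl)trimethylsilane F5. Copper-catalysed coupling of F5 with Grignard reagent 11, as in step 4, gives trimethyl(pentatriacont-1-yn-1-yl)silane F6. K2CO3 in MeOH/THF removes silicon to give 14.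

3. Step 4.
- **What may go wrong:** mono-selectivity may be lost through substitution at both ends of the dibromide, giving long hydrocarbons that co-crystallise with the product.
- **Fallback:** chemically differentiated termini replace statistical control. It sets out from 11 (made from 9) and comes back at 12.
- **Route:** 11 is coupled under the same copper catalysis with commercial 11-bromo-1-undecene to give tritriacont-1-ene F7. Radical-chain anti-Markovnikov hydrobromination (HBr gas, cat. dibenzoyl peroxide, heptane, 40 °C; peroxide effect) places bromine on the terminal carbon to give 12.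

Further compounds
F1 | step 7 | tritriacontylmagnesium bromide | CCCCCCCCCCCCCCCCCCCCCCCCCCCCCCCCC[Mg]Br
F2 | step 7 | tetratriacontanoic acid | CCCCCCCCCCCCCCCCCCCCCCCCCCCCCCCCCC(=O)O
F3 | step 7 | tetratriacontanoyl chloride | CCCCCCCCCCCCCCCCCCCCCCCCCCCCCCCCCC(=O)Cl
F4 | step 7 | 1-(2-hydroxy-4,6-dimethoxyphenyl)hexatriacontane-1,3-dione | CCCCCCCCCCCCCCCCCCCCCCCCCCCCCCCCCC(=O)CC(=O)c1c(O)cc(OC)cc1OC
F5 | step 5 | (13-bromotridec-1-yn-1-yl)trimethylsilane | C[Si](C)(C)C#CCCCCCCCCCCCBr
F6 | step 5 | trimethyl(pentatriacont-1-yn-1-yl)silane | CCCCCCCCCCCCCCCCCCCCCCCCCCCCCCCCCC#C[Si](C)(C)C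
F7 | step 4 | tritriacont-1-ene | CCCCCCCCCCCCCCCCCCCCCCCCCCCCCCCC=C
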